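**The question.** Which recipe leaves the most target after 4.0 d?

common to all: substrate 14 mM; precatalyst 0.5 mol%

|  | coupling partner | temperature | remark | time |
|---|---|---|---|---|
| spring | 1.2 equiv | 20 °C | run made earlier |  |
| midnight | 0.60 equiv | 31 °C | run made earlier |  |
| noon | 0.90 equiv | 20 °C | run made earlier |  |
| teal | 1.20 equiv | 25 °C | everything together at the start | 4.0 d |
| ochre | 1.20 equiv (in portions, 2, over 2.5 d) | 25 °C | first portion at the start, last at 2.5 d | 4.0 d |
| grey | 1.20 equiv (fed, over 2.5 d) |  | the addition at 5 °C, then warmed to 25 °C; the feed brings no volume worth counting | 4.0 d |
| green | 1.20 equiv (fed, over 2.5 d) | 25 °C | all else is in the flask from the start; the feed brings no volume worth counting | 4.0 d |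

| run | time / d | target / % |
|---|---|---|
| spring | 1.04 | 2.8 |
| spring | 2.08 | 10.1 |
| spring | 3.00 | 16.3 |
| spring | 4.00 | 24.7 |
| midnight | 0.208 | 1.2 |
| midnight | 0.417 | 2.0 |
| midnight | 1.04 | 7.3 |
| midnight | 2.50 | 19.4 |
| noon | 0.208 | 0 |
| noon | 0.417 | 0.4 |
| noon | 1.04 | 2.2 |
| noon | 2.50 | 10.5 |

(scatter of a reading: 0.5 percentage points)

1. the flask that comes out highest in amount of target, in percent of the substrate charged, or "all alike" when all lie within 1.5 percentage points (teal / ochre / grey / green / all alike)
2. target at the end, in percent of the substrate charged, teal
3. target at the end, in percent of the substrate charged, ochre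
4. target at the end, in percent of the substrate charged, grey
5. target at the end, in percent of the substrate charged, green

- the analysis behind the earlier runs scatters by 0.5 percentage points, standard deviation

**Straight line.** The bench habit is to read a slope and multiply by time: spring gains 8.4 percentage points between its last two readings. Noon, with 0.90 equiv of coupling partner, reaches 10.5 % at 2.50 d, while spring, with 1.2 equiv, already stands at 10.1 % at 2.08 d, so the rate is taken as first order in coupling partner and, by assumption, in substrate.

**Its border.** At spring's last reading, the product of substrate and coupling partner, reckoned from that reading, stands at 59.8 % of its starting value, so under the assumed orders the rate at fixed catalyst has fallen to that share, and a straight line is no fair reckoning that far out. Integrating the rate gives a clock that runs evenly at constant catalyst: with b the equivalents of coupling partner and x the target fraction, ln[(b − x)/(b(1 − x))]/(b − 1).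

**The pace.** The clock's gain per day of full catalyst is the pace. Over the last readings it gives 0.106 d⁻¹ in spring and 0.207 d⁻¹ in midnight. Extended back to zero, these lines show a lost time, the induction period, of 1.50 d and 0.389 d. Interpolating logarithms to 25 °C gives a pace of 0.144 d⁻¹ and a lost time of 0.812 d.

**The reckoning.** Run backwards, the clock puts teal at 36.6 %. Counting grey's cold days as lost leaves 0.816 d of full catalyst, hence 12.5 %. Ochre and green, with part of their coupling partner still to come until 2.5 d, are placed between these two.

**The result.** The forecast, a reckoning apart from the one above and higher on grey, gave 36 % for teal, 28 % for ochre, 16 % for grey and 29 % for green, with teal highest and the remark “Grey makes almost nothing cold”. The flasks give, in the same order, 37.9 %, 30.3 %, 13.9 % and 32.3 %, with teal highest. Through the pace, grey's result corresponds to 0.919 d of full catalyst. In grey at the end, precatalyst has a half-life of 0.72 d by its conversion into catalyst, shorter than the 5.1 d of substrate by the coupling step, and 78.8 % of the catalyst charge stands as catalyst.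

    precatalyst → catalyst (k = 0.0400 h⁻¹, Ea = 106 kJ mol⁻¹)
    substrate + coupling partner + catalyst → catalyst + target (k = 6900 M⁻² h⁻¹, Ea = 40.0 kJ mol⁻¹)
    (constants at 25 °C)

**Grey, read later.** Read at 10 d, grey's clock advances at the pace, less the lost time on the 21.2 % of precatalyst remaining at 4.00 d, which gives 56.3 %. The computed flask gives 58.9 %, which is 2.6 points higher.

(The runs come from a simulation with made-up constants; the scatter is artificial.)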